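## The problem

The target is a 7‑O‑alkylated umbelliferone whose terpenoid half is one cyclohexene carrying fifteen carbons. The ring is numbered here C1 (CH with isopropenyl), C2=C3 (methyl on C3), C4 (CH with the aryloxymethyl group), C5 (quaternary: methyl and 2‑carboxyethyl) and C6 (CH2). In this numbering the configuration is 1S,4R,5R, which is (1R,2R,5S) in the systematic name of the acid. Isopropenyl, aryloxymethyl and the acid chain lie on one face and the C5 methyl on the other.

There is no ring fusion to lean on. C4 and C5 are contiguous and one of them is quaternary; C1 is insulated from them by the C6 methylene. The two C5 substituents, methyl and CH2CH2CO2R, differ little in size, so C5 is better derived from an alkene geometry than from facial discrimination. For the same reason C4 and C5 can bias the later creation of C1 only weakly, and C1 needs reagent control.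

C1 is doubly allylic and C4 is allylic, so strong base or acid must be avoided once they are set; the 1,1‑disubstituted alkene is acid‑sensitive. The coumarin lactone does not survive hydride, Grignard reagents or zerovalent nickel and must be attached last, with the acid carried as an ester.

The feature that opens the ring to a short synthesis is this: C3 can be a ketone carbon, C3–C4–C5–C6 can be a cyclobutanone whose cis C4/C5 substituents come from a (Z)‑trisubstituted alkene, and C2–C1 with its isopropenyl group is the alkyne of 2‑methylbut‑1‑en‑3‑yne inserted between C3 and C6.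

## Retrosynthesis

**Aryl ether and acid.** The ArO–CH2 bond of 22 is cut and the acid is masked as its ethyl ester 20. This leads to the primary alcohol 18 and umbelliferone 19. Joining them last keeps the lactone and enoate of the coumarin away from every reductive and organometallic step. The forward reactions are a Mitsunobu etherification at a β‑branched primary carbon and a saponification whose acidic work‑up must re‑close any opened lactone.

**C3–CH3.** In 17 (the silyl ether of 18) the C3–methyl bond is cut to the enol triflate 16, made from ketone 15. A cross‑coupling fixes the alkene at C2=C3 without ambiguity. Methyl addition to the ketone followed by dehydration would give mixtures of C2=C3, C3=C4 and exocyclic alkenes. The forward steps need kinetic enolization at the C2 methylene (not at the C4 methine, whose enolate would expel the β‑silyloxy group) and a methylation that spares the ester.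

**C1–H.** Ketone 15 is traced to dienone 13 by removing the hydrogen at C1. This is the only point at which C1 is created. The forward reaction must deliver hydride to the β‑carbon of a β,β‑disubstituted enone in 1,4‑ and not 1,6‑fashion, and from the face of the C5 methyl. Trialkylborohydrides add 1,2 to such enones, so a ligated copper hydride is chosen; its chiral bisphosphine adds reagent control to the small substrate bias.

**C2–C3 and C1–C6 (key disconnection).** Dienone 13 is cut at C2–C3 and C1–C6 into cyclobutanone 11 and 2‑methylbut‑1‑en‑3‑yne 12. Neighbouring cuts (an intramolecular aldol at C1=C2, or a Diels–Alder across C3–C4/C5–C6) need acyclic or activated precursors that already hold the C4/C5 pair. This cut removes two ring carbons and the isopropenyl group in one operation and leaves a four‑membered ring. The forward reaction needs nickel to join C3 to the terminal alkyne carbon, to cleave C3–C6 and not C3–C4, and to leave the epimerizable C4 alone.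

**C3–C4 and C5–C6.** Cyclobutanone 11 is cut into the (Z)‑alkene 6 and a two‑carbon ketene equivalent, the keteniminium ion from acetamide 8 (made from amine 7). A suprafacial [2+2] turns the alkene geometry into the cis C4/C5 relation without having to tell methyl from CH2CH2CO2Et. The C2‑symmetric pyrrolidine is asked to choose the alkene face, and the electrophilic carbon must bond to the less substituted alkene carbon.

**The (Z)‑alkene.** Alkene 6 is cut at the C(sp2)–CH2 bond into alkenyl iodide 4 and the zinc homoenolate 5. Iodide 4 comes from but‑2‑yn‑1‑ol 1 through iodo alcohol 3, whose geometry is fixed by alkoxide‑directed hydroalumination. The same alkene could be cut out of nerol by degrading the distal double bond, but that costs two more steps.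

## Roads not taken

**Alternative 1:** The cut is through a cyclopropane: the bonds from a carbenoid carbon to C5 and C6. In the forward direction the achiral homoallylic diazoacetate A1 (a 2,6‑dimethylcyclohexa‑2,5‑dienylmethyl ester from a Birch reduction) is treated with Rh2(5S‑MEPY)4, dirhodium tetrakis[methyl 2‑oxopyrrolidine‑5(S)‑carboxylate]. The catalyst cyclopropanates one of the two enantiotopic ring alkenes and gives the cyclopropane‑fused lactone A2.
- Merits: one catalytic event sets C4 and the quaternary C5 with a well‑tested catalyst class; the starting material is a cheap arene; the C2=C3 alkene with its methyl is already present.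
- Weak points: A2 has a bare, doubly allylic CH2 at C1, where carbenoid C–H insertion can compete and where the isopropenyl group must later be introduced cis with no handle. The future chain is one carbon short. The cyclopropane must be opened at one specific bond.
- Comparison: on enantiocontrol of C4/C5 this road is better founded than the auxiliary‑controlled [2+2] of the chosen plan. The chosen plan has all fifteen terpenoid carbons at the right oxidation level in place after its key step, and C1 is already functionalized.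

**Alternative 2:** The cut is through the bonds from C1 to the central isopropenyl carbon and from C4 to the oxymethyl carbon, seen as the two new bonds of an intramolecular Diels–Alder. The 6,6‑disubstituted cyclohexa‑2,4‑dienone A3, from dearomatization of a phenol, carries an enol ester on its propanoate arm. Cycloaddition gives the bicyclo[2.2.2]octenone A4 with a seven‑membered lactone; a later Grob fragmentation releases the isopropenyl group and an aldehyde at C4.
- Merits: C1, C4 and C5 are fixed relative to one another by a rigid bicycle, so C1 is not left to a late facial choice; the C2=C3 alkene and its methyl arise directly.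
- Weak points: the quaternary C5 must be set in an enantioselective alkylative dearomatization; such dienones dimerize readily; the tether closes a seven‑membered ring; after fragmentation a ketone remains at C6, next to the quaternary carbon, and must be removed in the presence of an aldehyde and two alkenes.
- Comparison: in control of C1 this road is better than the chosen plan. The chosen plan is several steps shorter and has no carbonyl to delete.

**Alternative 3:** The cut is at C5–CH3 and C4–CH2OH. Me2CuLi adds to the 3‑substituted 5‑isopropenylcyclohexenone A5, and the regiospecific enolate is trapped at C4 by monomeric formaldehyde to give the hydroxymethyl ketone A6.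
- Merits: every reaction is textbook chemistry; C1 is present from the start and directs the cuprate trans to itself; the axial new methyl then sends formaldehyde to the opposite face, so C5 and C4 follow from C1 with the right sense.
- Weak points: A5 needs its own enantioselective synthesis. Aldol trapping next to a freshly made quaternary centre is inefficient and the β‑hydroxy ketone is prone to retro‑aldol loss of formaldehyde. The chain is carried as a silyloxypropyl group, which costs a deprotection and an oxidation in the presence of a second primary alcohol. The ketone‑to‑methylalkene sequence of the chosen plan is still required.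
- Comparison: in precedent and in the order of stereocentre creation this road is better than the chosen plan. The chosen plan takes C4/C5 from an alkene geometry instead of two successive facial selections, keeps the chain at the acid oxidation level, and builds the ring and the isopropenyl group in one step.

Key step: step 6

Assumption (remark on the chemistry): the sense of induction of the two chiral controllers cannot be derived from the substrate alone. The enantiomer of pyrrolidine amide 8 (both are equally available) is chosen so that 11 is formed as drawn. The (S)‑configured bisphosphine is written as the matched hand; its antipode, equally available, would be used if the opposite sense were found.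

## Route

Step 1
Reactants: 1 but‑2‑yn‑1‑ol
Product: 3 (Z)‑3‑iodobut‑2‑en‑1‑ol, via cyclic alkenylaluminate 2 (not isolated)
Conditions: NaAlH2(OCH2CH2OCH3)2, THF, 0 °C → rt; then I2, THF, −78 → 0 °C
Reagents that add atoms: iodine, II
Why: Alkoxide‑directed trans‑hydroalumination puts aluminium on C3 inside a five‑membered oxa‑aluminacycle, and iodinolysis with retention gives the (Z)‑3‑iodo alkenol; this geometry later becomes the cis C4/C5 relation.

Step 2
Reactants: 3 (Z)‑3‑iodobut‑2‑en‑1‑ol
Product: 4 (Z)‑tert‑butyl[(3‑iodobut‑2‑en‑1‑yl)oxy]diphenylsilane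
Conditions: t‑BuPh2SiCl, imidazole, CH2Cl2, 0 °C → rt
Reagents that add atoms: tert‑butyl(chloro)diphenylsilane, CC(C)(C)[Si](Cl)(c1ccccc1)c1ccccc1
Why: Standard silylation of a primary alcohol; the bulky, acid‑stable silyl ether survives triflic anhydride activation, nickel catalysis and the dilute acid work‑up of step 7.

Step 3
Reactants: 4 (Z)‑tert‑butyl[(3‑iodobut‑2‑en‑1‑yl)oxy]diphenylsilane; 5 (3‑ethoxy‑3‑oxopropyl)zinc bromide
Product: 6 ethyl (Z)‑6‑{[tert‑butyl(diphenyl)silyl]oxy}‑4‑methylhex‑4‑enoate
Conditions: Pd(PPh3)4 (5 mol%), THF, 40 °C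
Reagents that add atoms: none
Why: Negishi sp2–sp3 coupling of an alkenyl iodide with a zinc homoenolate goes with retention of alkene geometry and tolerates the ester, so the chain ends up cis to the silyloxymethyl group.

Step 4
Reactants: 7 trans‑2,5‑dimethylpyrrolidine
Product: 8 1‑(trans‑2,5‑dimethylpyrrolidin‑1‑yl)ethan‑1‑one
Conditions: Ac2O, Et3N, CH2Cl2, 0 °C → rt
Reagents that add atoms: acetic anhydride, CC(=O)OC(C)=O
Why: Simple N‑acylation of a secondary amine gives the C2‑symmetric acetamide that serves as the chiral ketene equivalent.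

Step 5
Reactants: 6 ethyl (Z)‑6‑{[tert‑butyl(diphenyl)silyl]oxy}‑4‑methylhex‑4‑enoate; 8 1‑(trans‑2,5‑dimethylpyrrolidin‑1‑yl)ethan‑1‑one, used as whichever enantiomer delivers the (1R,2S) cyclobutanone
Product: 11 ethyl 3‑[(1R,2S)‑2‑{[tert‑butyl(diphenyl)silyl]oxymethyl}‑1‑methyl‑3‑oxocyclobutyl]propanoate, via keteniminium triflate 9 (not isolated), via cyclobutaniminium triflate 10 (not isolated)
Conditions: Tf2O, 2,6‑di‑tert‑butyl‑4‑methylpyridine, ClCH2CH2Cl, 0 → 70 °C; then aq. NaHCO3, rt
Reagents that add atoms: water, O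
Why: Ghosez keteniminium–alkene [2+2] cycloaddition: the electrophilic central carbon bonds to the less substituted alkene carbon (C4) and the methylene closes on the tertiary carbon (C5), suprafacially, so the (Z)‑alkene gives the cis silyloxymethyl/chain pair; the C2‑symmetric pyrrolidine selects the alkene face and so sets the absolute configuration of C4 and C5 before mild hydrolysis releases the ketone and the auxiliary.

Step 6
Reactants: 11 ethyl 3‑[(1R,2S)‑2‑{[tert‑butyl(diphenyl)silyl]oxymethyl}‑1‑methyl‑3‑oxocyclobutyl]propanoate; 12 2‑methylbut‑1‑en‑3‑yne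
Product: 13 ethyl 3‑[(1R,2S)‑2‑{[tert‑butyl(diphenyl)silyl]oxymethyl}‑1‑methyl‑3‑oxo‑5‑(prop‑1‑en‑2‑yl)cyclohex‑4‑en‑1‑yl]propanoate
Conditions: Ni(cod)2 (10 mol%), PCy3 (20 mol%), toluene, 90 °C, sealed vessel, 12 added in portions
Reagents that add atoms: none
Why: Proposed new method: zerovalent nickel on PCy3 is expected to couple the carbonyl carbon C3 of 11 with the terminal alkyne carbon of 12 by oxidative cyclization to a spiro oxanickelacyclopentene, the conjugated alkene of the enyne holding nickel at the internal alkyne carbon; β‑carbon elimination then opens the strained ring and reductive elimination from the seven‑membered nickelacycle forms C1–C6. The closest known reaction type is the Ni(cod)2/phosphine‑catalysed insertion of internal alkynes into 3‑substituted and 3,3‑disubstituted cyclobutanones to give cyclohex‑2‑enones; a terminal 1,3‑enyne and a 2,3,3‑trisubstituted cyclobutanone have not been shown. The six‑membered ring closes by C(sp2)–C(sp3) reductive elimination at nickel, a two‑carbon ring expansion (formal [4+2]) and not a cyclization of an open chain. No stereocentre is created; the quaternary C5 cannot change, and C4 is carried through as long as the C3–C4 bond stays intact and the medium stays neutral. Alkyne orientation (C3 to the CH terminus) should follow from the alkene‑directing effect of 1,3‑enynes in nickel oxidative cyclizations and from the small size of the unsubstituted terminus at a hindered ketone. Cleavage of C3–C6 and not C3–C4 should follow because migration of the methylene gives a primary, neopentyl‑type alkylnickel with no β‑hydrogen, whereas C4 is secondary and carries a β‑silyloxy group. Insertion in preference to alkyne oligomerization is addressed by keeping the stationary concentration of 12 low.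

Step 7
Reactants: 13 ethyl 3‑[(1R,2S)‑2‑{[tert‑butyl(diphenyl)silyl]oxymethyl}‑1‑methyl‑3‑oxo‑5‑(prop‑1‑en‑2‑yl)cyclohex‑4‑en‑1‑yl]propanoate
Product: 15 ethyl 3‑[(1R,2S,5S)‑2‑{[tert‑butyl(diphenyl)silyl]oxymethyl}‑1‑methyl‑3‑oxo‑5‑(prop‑1‑en‑2‑yl)cyclohexyl]propanoate, via silyl enol ether 14 (not isolated)
Conditions: Cu(OAc)2 (5 mol%), (S)‑DTBM‑SEGPHOS (5.5 mol%), (EtO)2MeSiH, toluene, −20 → 0 °C; then 1 M HCl, THF, 0 °C
Reagents that add atoms: none
Why: Ligated copper hydride conjugate reduction (asymmetric 1,4‑hydrosilylation) of a β,β‑disubstituted cyclohexenone, the class to which 3,5,5‑trimethylcyclohexenone belongs; hydride should enter C1 on the face of the C5 methyl, where the ligand hand, (S)‑5,5′‑bis[di(3,5‑di‑tert‑butyl‑4‑methoxyphenyl)phosphino]‑4,4′‑bi‑1,3‑benzodioxole, is chosen to reinforce the small intrinsic preference for attack past the smaller C5 substituent, and isolation of the ketone allows removal of any C1 epimer.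

Step 8
Reactants: 15 ethyl 3‑[(1R,2S,5S)‑2‑{[tert‑butyl(diphenyl)silyl]oxymethyl}‑1‑methyl‑3‑oxo‑5‑(prop‑1‑en‑2‑yl)cyclohexyl]propanoate
Product: 16 ethyl 3‑[(1R,2S,5S)‑2‑{[tert‑butyl(diphenyl)silyl]oxymethyl}‑1‑methyl‑5‑(prop‑1‑en‑2‑yl)‑3‑(trifluoromethylsulfonyloxy)cyclohex‑3‑en‑1‑yl]propanoate
Conditions: KN(SiMe3)2, THF, −78 °C; then PhNTf2, −78 → 0 °C
Reagents that add atoms: N‑phenylbis(trifluoromethanesulfonimide), O=S(=O)(N(c1ccccc1)S(=O)(=O)C(F)(F)F)C(F)(F)F
Why: Kinetic deprotonation by a bulky amide takes the accessible C2 methylene and not the C4 methine beside the quaternary carbon, and O‑triflation of that enolate fixes the alkene at C2=C3; the ketone is deprotonated well before the ester at −78 °C.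

Step 9
Reactants: 16 ethyl 3‑[(1R,2S,5S)‑2‑{[tert‑butyl(diphenyl)silyl]oxymethyl}‑1‑methyl‑5‑(prop‑1‑en‑2‑yl)‑3‑(trifluoromethylsulfonyloxy)cyclohex‑3‑en‑1‑yl]propanoate
Product: 17 ethyl 3‑[(1R,2R,5S)‑2‑{[tert‑butyl(diphenyl)silyl]oxymethyl}‑1,3‑dimethyl‑5‑(prop‑1‑en‑2‑yl)cyclohex‑3‑en‑1‑yl]propanoate
Conditions: Fe(acac)3 (5 mol%), MeMgBr, THF/NMP, −30 °C
Reagents that add atoms: methylmagnesium bromide, C[Mg]Br
Why: Iron‑catalysed cross‑coupling of an enol triflate with a Grignard reagent is faster at −30 °C than Grignard addition to an ester and places the methyl on C3 without touching the alkene position or the stereocentres.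

Step 10
Reactants: 17 ethyl 3‑[(1R,2R,5S)‑2‑{[tert‑butyl(diphenyl)silyl]oxymethyl}‑1,3‑dimethyl‑5‑(prop‑1‑en‑2‑yl)cyclohex‑3‑en‑1‑yl]propanoate
Product: 18 ethyl 3‑[(1R,2R,5S)‑2‑(hydroxymethyl)‑1,3‑dimethyl‑5‑(prop‑1‑en‑2‑yl)cyclohex‑3‑en‑1‑yl]propanoate
Conditions: Bu4NF, AcOH, THF, 0 °C → rt
Reagents that add atoms: none
Why: Fluoride cleavage of the silyl ether; the acetic acid buffer keeps the liberated alkoxide protonated so that it neither lactonizes onto the cis ester chain nor isomerizes the doubly allylic C1.

Step 11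
Reactants: 18 ethyl 3‑[(1R,2R,5S)‑2‑(hydroxymethyl)‑1,3‑dimethyl‑5‑(prop‑1‑en‑2‑yl)cyclohex‑3‑en‑1‑yl]propanoate; 19 umbelliferone (7‑hydroxy‑2H‑chromen‑2‑one)
Product: 20 ethyl 3‑[(1R,2R,5S)‑1,3‑dimethyl‑2‑{[(2‑oxo‑2H‑chromen‑7‑yl)oxy]methyl}‑5‑(prop‑1‑en‑2‑yl)cyclohex‑3‑en‑1‑yl]propanoate
Conditions: PPh3, DIAD, THF, 0 °C → rt
Reagents that add atoms: none
Why: Mitsunobu etherification of a primary alcohol with an acidic phenol under neutral conditions; the reacting carbon is not a stereocentre, and neither the lactone nor the alkenes are affected.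

Step 12
Reactants: 20 ethyl 3‑[(1R,2R,5S)‑1,3‑dimethyl‑2‑{[(2‑oxo‑2H‑chromen‑7‑yl)oxy]methyl}‑5‑(prop‑1‑en‑2‑yl)cyclohex‑3‑en‑1‑yl]propanoate
Product: 22 3‑[(1R,2R,5S)‑1,3‑dimethyl‑2‑{[(2‑oxo‑2H‑chromen‑7‑yl)oxy]methyl}‑5‑(prop‑1‑en‑2‑yl)cyclohex‑3‑en‑1‑yl]propanoic acid (CNP0301632.1), via ring‑opened trilithium coumarinate 21 (not isolated)
Conditions: LiOH, THF/H2O, rt; then 1 M HCl to pH 2
Reagents that add atoms: lithium hydroxide, [Li+].[OH-]
Why: Saponification of the ethyl ester; hydroxide also opens the coumarin to the (Z)‑2‑hydroxycinnamate, which keeps its cis geometry at room temperature and lactonizes again spontaneously on acidification, and the cold, brief acid contact leaves the isopropenyl group untouched.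

## Compound list

1 | but‑2‑yn‑1‑ol | CC#CCO | starting material
2 | sodium 2,2‑bis(2‑methoxyethoxy)‑3‑methyl‑2,5‑dihydro‑1,2‑oxaluminol‑2‑uide (cyclic alkenylaluminate) | [Na+].CC1=CCO[Al-]1(OCCOC)OCCOC | intermediate
3 | (Z)‑3‑iodobut‑2‑en‑1‑ol | C/C(I)=C/CO | intermediate
4 | (Z)‑tert‑butyl[(3‑iodobut‑2‑en‑1‑yl)oxy]diphenylsilane | C/C(I)=C/CO[Si](c1ccccc1)(c1ccccc1)C(C)(C)C | intermediate
5 | (3‑ethoxy‑3‑oxopropyl)zinc bromide | CCOC(=O)CC[Zn]Br | starting material
6 | ethyl (Z)‑6‑{[tert‑butyl(diphenyl)silyl]oxy}‑4‑methylhex‑4‑enoate | CCOC(=O)CC/C(C)=C\CO[Si](c1ccccc1)(c1ccccc1)C(C)(C)C | intermediate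
7 | trans‑2,5‑dimethylpyrrolidine (one enantiomer; drawn without its configuration here and in 8–10) | CC1CCC(C)N1 | starting material
8 | 1‑(trans‑2,5‑dimethylpyrrolidin‑1‑yl)ethan‑1‑one | CC1CCC(C)N1C(C)=O | intermediate
9 | trans‑1‑ethenylidene‑2,5‑dimethylpyrrolidin‑1‑ium triflate (keteniminium salt) | CC1CCC(C)[N+]1=C=C.[O-]S(=O)(=O)C(F)(F)F | intermediate
10 | cyclobutaniminium triflate of 11 with trans‑2,5‑dimethylpyrrolidine (ring centres as in 11) | CC1CCC(C)[N+]1=C1C[C@@](C)(CCC(=O)OCC)[C@H]1CO[Si](c1ccccc1)(c1ccccc1)C(C)(C)C.[O-]S(=O)(=O)C(F)(F)F | intermediate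
11 | ethyl 3‑[(1R,2S)‑2‑{[tert‑butyl(diphenyl)silyl]oxymethyl}‑1‑methyl‑3‑oxocyclobutyl]propanoate (silyloxymethyl cis to the ester chain) | O=C1C[C@@](C)(CCC(=O)OCC)[C@H]1CO[Si](c1ccccc1)(c1ccccc1)C(C)(C)C | intermediate
12 | 2‑methylbut‑1‑en‑3‑yne | C=C(C)C#C | starting material
13 | ethyl 3‑[(1R,2S)‑2‑{[tert‑butyl(diphenyl)silyl]oxymethyl}‑1‑methyl‑3‑oxo‑5‑(prop‑1‑en‑2‑yl)cyclohex‑4‑en‑1‑yl]propanoate | C=C(C)C1=CC(=O)[C@H](CO[Si](c2ccccc2)(c2ccccc2)C(C)(C)C)[C@](C)(CCC(=O)OCC)C1 | intermediate
14 | diethoxy(methyl)silyl enol ether of 15 (C2=C3 enol ether; centres as in 15) | C=C(C)[C@@H]1C=C(O[Si](C)(OCC)OCC)[C@H](CO[Si](c2ccccc2)(c2ccccc2)C(C)(C)C)[C@](C)(CCC(=O)OCC)C1 | intermediate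
15 | ethyl 3‑[(1R,2S,5S)‑2‑{[tert‑butyl(diphenyl)silyl]oxymethyl}‑1‑methyl‑3‑oxo‑5‑(prop‑1‑en‑2‑yl)cyclohexyl]propanoate | C=C(C)[C@@H]1CC(=O)[C@H](CO[Si](c2ccccc2)(c2ccccc2)C(C)(C)C)[C@](C)(CCC(=O)OCC)C1 | intermediate
16 | ethyl 3‑[(1R,2S,5S)‑2‑{[tert‑butyl(diphenyl)silyl]oxymethyl}‑1‑methyl‑5‑(prop‑1‑en‑2‑yl)‑3‑(trifluoromethylsulfonyloxy)cyclohex‑3‑en‑1‑yl]propanoate | C=C(C)[C@@H]1C=C(OS(=O)(=O)C(F)(F)F)[C@H](CO[Si](c2ccccc2)(c2ccccc2)C(C)(C)C)[C@](C)(CCC(=O)OCC)C1 | intermediate
17 | ethyl 3‑[(1R,2R,5S)‑2‑{[tert‑butyl(diphenyl)silyl]oxymethyl}‑1,3‑dimethyl‑5‑(prop‑1‑en‑2‑yl)cyclohex‑3‑en‑1‑yl]propanoate | C=C(C)[C@@H]1C=C(C)[C@H](CO[Si](c2ccccc2)(c2ccccc2)C(C)(C)C)[C@](C)(CCC(=O)OCC)C1 | intermediate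
18 | ethyl 3‑[(1R,2R,5S)‑2‑(hydroxymethyl)‑1,3‑dimethyl‑5‑(prop‑1‑en‑2‑yl)cyclohex‑3‑en‑1‑yl]propanoate | C=C(C)[C@@H]1C=C(C)[C@H](CO)[C@](C)(CCC(=O)OCC)C1 | intermediate
19 | umbelliferone (7‑hydroxy‑2H‑chromen‑2‑one) | O=c1ccc2ccc(O)cc2o1 | starting material
20 | ethyl 3‑[(1R,2R,5S)‑1,3‑dimethyl‑2‑{[(2‑oxo‑2H‑chromen‑7‑yl)oxy]methyl}‑5‑(prop‑1‑en‑2‑yl)cyclohex‑3‑en‑1‑yl]propanoate | C=C(C)[C@@H]1C=C(C)[C@H](COc2ccc3ccc(=O)oc3c2)[C@](C)(CCC(=O)OCC)C1 | intermediate
21 | trilithium salt of the ring‑opened (Z)‑2‑hydroxycinnamate diacid derived from 20 | [Li+].[Li+].[Li+].C=C(C)[C@@H]1C=C(C)[C@H](COc2ccc(/C=C\C(=O)[O-])c([O-])c2)[C@](C)(CCC(=O)[O-])C1 | intermediate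
22 | 3‑[(1R,2R,5S)‑1,3‑dimethyl‑2‑{[(2‑oxo‑2H‑chromen‑7‑yl)oxy]methyl}‑5‑(prop‑1‑en‑2‑yl)cyclohex‑3‑en‑1‑yl]propanoic acid | C=C(C)[C@@H]1C=C(C)[C@H](COc2ccc3ccc(=O)oc3c2)[C@](C)(CCC(=O)O)C1 | target

## Step count and least certain steps

Total steps: 12. Longest linear sequence: 11 (steps 1, 2, 3, 5–12 from but‑2‑yn‑1‑ol; step 4 is a one‑step side branch).

**Step 6 (key step, proposed new method).** The most likely failure is nickel‑mediated oligomerization of the terminal enyne outrunning its capture by the ketone. Oxidative cyclization at a ketone flanked by an α‑substituent is slow, while terminal alkynes trimerize readily at zerovalent nickel. The fallback uses known chemistry, sets out from 11 and returns at 13.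
- Kinetic enol silylation at the methylene side (LiN(i‑Pr)2, Me3SiCl, −78 °C) gives the trimethylsilyl enol ether F1.
- [2+2] cycloaddition with dichloroketene (Cl3CCOCl, zinc–copper couple) gives the bicyclic dichlorocyclobutanone F2.
- Zinc in acetic acid removes the chlorines, and aqueous acid triggers retro‑aldol opening of the central bond. This is the established two‑carbon ring expansion of ketone silyl enol ethers, and it gives the cyclohexane‑1,3‑dione F3.
- O‑Triflation at the less hindered carbonyl (Tf2O, Et3N, −78 °C) gives the vinylogous triflate F4.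
- Suzuki coupling with isopropenylboronic acid pinacol ester (Pd(PPh3)4, K3PO4, dioxane/water) gives 13.

**Step 5.** The most likely failure is incomplete face selection by the auxiliary, giving 11 of low enantiomeric purity, because the unsubstituted keteniminium carbon offers the alkene little steric differentiation. A stepwise closure could also let the ester carbonyl intercept the tertiary cation. The fallback sets out from 6 and returns at 11. A catalytic enantioselective allenoate–alkene [2+2] of 6 with 2,2,2‑trifluoroethyl buta‑2,3‑dienoate, promoted by a chiral oxazaborolidine‑based Lewis acid, gives the alkylidenecyclobutane F5 with the same regiochemistry. Ozonolysis (O3, CH2Cl2, −78 °C; Me2S) of its exocyclic alkene gives 11.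

**Step 7.** The most likely failure is hydride delivery to the unhindered terminal carbon of the isopropenyl group (1,6‑reduction) in competition with the hindered C1. Face selection at C1 is also at risk, because the two C5 substituents differ little. The fallback masks the distal alkene; it sets out from 13 and returns at 15.
- Thiophenol with catalytic Et3N adds at the terminal carbon and the enone re‑conjugates, giving the δ‑phenylthio enone F6, an ordinary β,β‑dialkyl cyclohexenone.
- The same copper hydride/(S)‑bisphosphine reduction then gives the sulfide ketone F7.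
- NaIO4 in aqueous methanol gives the sulfoxide F8.
- Thermolysis in toluene at 110 °C eliminates toward the only β‑hydrogen and restores the isopropenyl group in 15.

**Step 11.** The most likely failure is slow displacement at the β‑branched primary carbon, so that the activated alcohol is diverted to alkylation of the hydrazide by‑product or to elimination. The fallback sets out from 18 and returns at 20. Sulfonylation (Tf2O, 2,6‑lutidine, CH2Cl2, −78 °C) gives the primary triflate F9, which is displaced by the caesium salt of 19 (Cs2CO3, DMF, 0 °C → rt) to give 20.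

## Further compounds

F1 | step 6 | trimethylsilyl enol ether of 11 at the methylene side (1‑trimethylsilyloxycyclobutene; ring stereocentres as in 11) | C[Si](C)(C)OC1=C[C@@](C)(CCC(=O)OCC)[C@H]1CO[Si](c1ccccc1)(c1ccccc1)C(C)(C)C
F2 | step 6 | 2,2‑dichloro‑1‑(trimethylsilyloxy)bicyclo[2.2.0]hexan‑3‑one bearing the 5‑methyl, 5‑(2‑ethoxycarbonylethyl) and 6‑(silyloxymethyl) groups of 11 (cis‑fused; bridgehead centres not carried into 13) | C[Si](C)(C)OC12C(Cl)(Cl)C(=O)C1[C@@](C)(CCC(=O)OCC)[C@H]2CO[Si](c1ccccc1)(c1ccccc1)C(C)(C)C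
F3 | step 6 | ethyl 3‑[(1R,2S)‑2‑{[tert‑butyl(diphenyl)silyl]oxymethyl}‑1‑methyl‑3,5‑dioxocyclohexyl]propanoate | O=C1CC(=O)[C@H](CO[Si](c2ccccc2)(c2ccccc2)C(C)(C)C)[C@](C)(CCC(=O)OCC)C1
F4 | step 6 | ethyl 3‑[(1R,2S)‑2‑{[tert‑butyl(diphenyl)silyl]oxymethyl}‑1‑methyl‑3‑oxo‑5‑(trifluoromethylsulfonyloxy)cyclohex‑4‑en‑1‑yl]propanoate | FC(F)(F)S(=O)(=O)OC1=CC(=O)[C@H](CO[Si](c2ccccc2)(c2ccccc2)C(C)(C)C)[C@](C)(CCC(=O)OCC)C1
F5 | step 5 | 2,2,2‑trifluoroethyl 2‑[2‑{[tert‑butyl(diphenyl)silyl]oxymethyl}‑3‑(3‑ethoxy‑3‑oxopropyl)‑3‑methylcyclobutylidene]acetate (ring stereocentres as in 11; alkene geometry immaterial) | FC(F)(F)COC(=O)C=C1C[C@@](C)(CCC(=O)OCC)[C@H]1CO[Si](c1ccccc1)(c1ccccc1)C(C)(C)C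
F6 | step 7 | ethyl 3‑[(1R,2S)‑2‑{[tert‑butyl(diphenyl)silyl]oxymethyl}‑1‑methyl‑3‑oxo‑5‑[1‑(phenylsulfanyl)propan‑2‑yl]cyclohex‑4‑en‑1‑yl]propanoate (both epimers at the side‑chain carbon) | CC(CSc1ccccc1)C1=CC(=O)[C@H](CO[Si](c2ccccc2)(c2ccccc2)C(C)(C)C)[C@](C)(CCC(=O)OCC)C1
F7 | step 7 | ethyl 3‑[(1R,2S,5S)‑2‑{[tert‑butyl(diphenyl)silyl]oxymethyl}‑1‑methyl‑3‑oxo‑5‑[1‑(phenylsulfanyl)propan‑2‑yl]cyclohexyl]propanoate (both epimers at the side‑chain carbon) | CC(CSc1ccccc1)[C@@H]1CC(=O)[C@H](CO[Si](c2ccccc2)(c2ccccc2)C(C)(C)C)[C@](C)(CCC(=O)OCC)C1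
F8 | step 7 | ethyl 3‑[(1R,2S,5S)‑2‑{[tert‑butyl(diphenyl)silyl]oxymethyl}‑1‑methyl‑3‑oxo‑5‑[1‑(phenylsulfinyl)propan‑2‑yl]cyclohexyl]propanoate (mixture at side‑chain carbon and sulfur) | CC(CS(=O)c1ccccc1)[C@@H]1CC(=O)[C@H](CO[Si](c2ccccc2)(c2ccccc2)C(C)(C)C)[C@](C)(CCC(=O)OCC)C1
F9 | step 11 | ethyl 3‑[(1R,2R,5S)‑1,3‑dimethyl‑5‑(prop‑1‑en‑2‑yl)‑2‑{[(trifluoromethylsulfonyl)oxy]methyl}cyclohex‑3‑en‑1‑yl]propanoate | C=C(C)[C@@H]1C=C(C)[C@H](COS(=O)(=O)C(F)(F)F)[C@](C)(CCC(=O)OCC)C1
A1 | alternative 1 | (2,6‑dimethylcyclohexa‑2,5‑dien‑1‑yl)methyl 2‑diazoacetate | CC1=CCC=C(C)C1COC(=O)C=[N+]=[N-]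
A2 | alternative 1 | cyclopropane‑fused cis‑bicyclic δ‑lactone retaining the C2=C3 alkene | C1C=C(C)[C@@H]2COC(=O)[C@H]3[C@]2(C)[C@@H]13
A3 | alternative 2 | (Z)‑3‑[tert‑butyl(dimethyl)silyl]oxy‑2‑methylprop‑1‑en‑1‑yl 3‑(1,3‑dimethyl‑6‑oxocyclohexa‑2,4‑dien‑1‑yl)propanoate | O=C1C=CC(C)=C[C@]1(C)CCC(=O)O/C=C(/C)CO[Si](C)(C)C(C)(C)C
A4 | alternative 2 | bicyclo[2.2.2]octenone fused to a seven‑membered lactone | O=C1[C@H]2C=C(C)[C@H]3[C@]1(C)CCC(=O)O[C@H]3[C@@]2(C)CO[Si](C)(C)C(C)(C)C
A5 | alternative 3 | (5S)‑3‑{3‑[tert‑butyl(dimethyl)silyl]oxypropyl}‑5‑(prop‑1‑en‑2‑yl)cyclohex‑2‑en‑1‑one | C=C(C)[C@@H]1CC(=O)C=C(CCCO[Si](C)(C)C(C)(C)C)C1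
A6 | alternative 3 | 2‑(hydroxymethyl)‑3‑methyl‑3‑(3‑silyloxypropyl)‑5‑(prop‑1‑en‑2‑yl)cyclohexanone | C=C(C)[C@@H]1CC(=O)[C@H](CO)[C@](C)(CCCO[Si](C)(C)C(C)(C)C)C1
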